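**Plan**

- Retrosynthesis: the C1 methyl imine is read as a decarboxylated C1–CH2–CO2t-Bu enamino ester, one oxidation level above a tetrahydroisoquinoline-1-acetate. Ring B (the nitrogen ring) of that acetate is cut at C4–C4a, C8a–C1 and N2–C1 at once, leaving a C8a aryl iodide, an (S)-2-methylaziridine and tert-butyl acrylate.
- The iodide is cut at the C7–C1′ biaryl bond into a 2-bromoresorcinol mono-ether (ring A) and a naphthyl boronate. Ring D of the naphthalene (oxygen and methyl) is grown onto ring C (C1′ and OMe) by Stobbe condensation and Friedel–Crafts closure.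
- Enabling feature: in ring A, C8a sits between C8–OMe and C4a–H. C4a is meta to O6 and O8, so electrophiles cannot reach it, but it is the only free position ortho to a C8a–palladium bond, and the C8 methoxy group is the ortho substituent a norbornene relay needs.
- Forward order: rings C and D, then the biaryl union with ring A, iodination and O-methylation, ring B in one operation, and finally oxidation level and unmasking.
- Stereochemistry: C3 (S) comes from L-alaninol through the aziridine and is never a reaction site. The C1 centre made in the key step is transient.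
- Tactics: iodine is placed ortho to a still free C8 hydroxyl (para to the C6 ether), the innate site of 3-alkoxyphenols, and the phenol is methylated afterwards. MOM ethers allow one final acid step to unmask everything.

Key step: step 13

Assumption: the target string fixes only C3 and leaves the C7–C1′ axis open, so the axis is not controlled and every biaryl from 12 on is carried as the mixture of rotational isomers about it.

**Route**

Step 1
Reactants: 1 2-bromo-5-methoxybenzaldehyde; 2 diethyl succinate
Product: 3 (E)-4-(2-bromo-5-methoxyphenyl)-3-(ethoxycarbonyl)but-3-enoic acid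
Conditions: KOt-Bu, t-BuOH, reflux; then aq. HCl
Reagents that add atoms: none
Why: Stobbe condensation, in which the succinate enolate adds to the aldehyde, the alkoxide lactonises and base-induced ring opening gives the half-ester with the aryl group cis to the CH2CO2H arm, the (E) geometry the next ring closure needs.

Step 2
Reactants: 3 (E)-4-(2-bromo-5-methoxyphenyl)-3-(ethoxycarbonyl)but-3-enoic acid
Product: 4 ethyl 4-acetoxy-8-bromo-5-methoxynaphthalene-2-carboxylate
Conditions: Ac2O, NaOAc, reflux
Reagents that add atoms: acetic anhydride, CC(=O)OC(C)=O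
Why: Intramolecular Friedel–Crafts acylation of the mixed anhydride builds ring D, enolisation and O-acetylation follow, and because bromine blocks one ortho carbon the closure can only occur next to the methoxy group, which fixes the peri dioxygen pattern.

Step 3
Reactants: 4 ethyl 4-acetoxy-8-bromo-5-methoxynaphthalene-2-carboxylate
Product: 5 5-bromo-3-(hydroxymethyl)-8-methoxynaphthalen-1-ol
Conditions: LiAlH4, THF, 0 °C → rt; aqueous work-up
Reagents that add atoms: none
Why: Ester reduction with LiAlH4 turns the ethyl ester into the primary alcohol and cleaves the aryl acetate in the same operation, while the aryl bromide is inert to the hydride at this temperature.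

Step 4
Reactants: 5 5-bromo-3-(hydroxymethyl)-8-methoxynaphthalen-1-ol
Product: 6 [8-bromo-5-methoxy-4-(methoxymethoxy)naphthalen-2-yl]methanol
Conditions: MOMCl (1.05 equiv), K2CO3, DMF, 0 °C → rt
Reagents that add atoms: chloromethyl methyl ether, COCCl
Why: Williamson-type O-alkylation in which carbonate ionises only the naphthol, so the phenoxide outruns the neutral primary alcohol for the single equivalent of reagent.

Step 5
Reactants: 6 [8-bromo-5-methoxy-4-(methoxymethoxy)naphthalen-2-yl]methanol
Product: 7 1-bromo-7-(bromomethyl)-4-methoxy-5-(methoxymethoxy)naphthalene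
Conditions: CBr4, PPh3, CH2Cl2, 0 °C
Reagents that add atoms: carbon tetrabromide, BrC(Br)(Br)Br
Why: Appel reaction, in which bromide displaces the alkoxyphosphonium salt of the primary benzylic alcohol under neutral conditions that spare the acetal and the aryl bromide.

Step 6
Reactants: 7 1-bromo-7-(bromomethyl)-4-methoxy-5-(methoxymethoxy)naphthalene
Product: 8 1-bromo-4-methoxy-5-(methoxymethoxy)-7-methylnaphthalene
Conditions: LiBHEt3, THF, 0 °C
Reagents that add atoms: none
Why: SN2 hydride displacement of a benzylic bromide by LiBHEt3 is fast at 0 °C and far outpaces any attack on the aryl bromide.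

Step 7
Reactants: 8 1-bromo-4-methoxy-5-(methoxymethoxy)-7-methylnaphthalene
Product: 9 2-[4-methoxy-5-(methoxymethoxy)-7-methylnaphthalen-1-yl]-4,4,5,5-tetramethyl-1,3,2-dioxaborolane
Conditions: B2pin2, PdCl2(dppf) (5 mol %), KOAc, 1,4-dioxane, 90 °C
Reagents that add atoms: bis(pinacolato)diboron, CC1(C)OB(OC1(C)C)B1OC(C)(C)C(C)(C)O1
Why: Miyaura borylation of an aryl bromide tolerates the ethers and the peri C–H next to the reacting carbon.

Step 8
Reactants: 10 2-bromoresorcinol
Product: 11 2-bromo-3-(methoxymethoxy)phenol
Conditions: MOMCl (1.0 equiv), K2CO3, acetone, 0 °C → rt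
Reagents that add atoms: chloromethyl methyl ether, COCCl
Why: Statistical mono-O-alkylation (Williamson type) of a symmetric diol with one equivalent of reagent, the mono-ether being separated by chromatography from the bis-ether and from diol that is recycled.

Step 9
Reactants: 11 2-bromo-3-(methoxymethoxy)phenol; 9 2-[4-methoxy-5-(methoxymethoxy)-7-methylnaphthalen-1-yl]-4,4,5,5-tetramethyl-1,3,2-dioxaborolane
Product: 12 2-[4-methoxy-5-(methoxymethoxy)-7-methylnaphthalen-1-yl]-3-(methoxymethoxy)phenol
Conditions: Pd(OAc)2 (5 mol %), SPhos (10 mol %), K3PO4 (3 equiv), toluene/H2O 10:1, 100 °C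
Reagents that add atoms: none
Why: Suzuki–Miyaura coupling with a bulky dialkylbiarylphosphine, the ligand class suited to di-ortho-substituted bromides, forms the C7–C1′ bond while the free phenol is carried as its phenoxide.

Step 10
Reactants: 12 2-[4-methoxy-5-(methoxymethoxy)-7-methylnaphthalen-1-yl]-3-(methoxymethoxy)phenol
Product: 13 6-iodo-2-[4-methoxy-5-(methoxymethoxy)-7-methylnaphthalen-1-yl]-3-(methoxymethoxy)phenol
Conditions: I2 (1.0 equiv), NaHCO3, THF/H2O 1:1, 0 °C → rt
Reagents that add atoms: iodine, II
Why: Electrophilic iodination of a phenol, in which 3-alkoxyphenols are known to take iodine ortho to the hydroxyl and para to the alkoxy group under these conditions, the other activated site is shielded by the MOM group that the naphthyl neighbour pushes toward it, and molecular iodine with bicarbonate does not attack aryl ethers such as the naphthalene.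

Step 11
Reactants: 13 6-iodo-2-[4-methoxy-5-(methoxymethoxy)-7-methylnaphthalen-1-yl]-3-(methoxymethoxy)phenol
Product: 14 1-[3-iodo-2-methoxy-6-(methoxymethoxy)phenyl]-4-methoxy-5-(methoxymethoxy)-7-methylnaphthalene
Conditions: MeI, K2CO3, DMF, rt
Reagents that add atoms: iodomethane, CI
Why: Williamson O-methylation of the only free phenol works with the small electrophile even though iodine and the naphthyl group flank the oxygen, and it completes the C8a–I, C8–OMe, C7–aryl, C6–OMOM array.

Step 12
Reactants: 15 L-alaninol
Product: 17 (S)-2-methyl-1-(2-nitrophenylsulfonyl)aziridine, via N,O-bis(nosyl)alaninol 16 (not isolated)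
Conditions: 2-NsCl (2.2 equiv), Et3N (4 equiv), DMAP (cat.), CH2Cl2, 0 °C → rt
Reagents that add atoms: 2-nitrobenzenesulfonyl chloride, O=S(=O)(Cl)c1ccccc1[N+](=O)[O-]
Why: Double sulfonylation followed by a Wenker-type 3-exo-tet displacement of the primary nosylate by the sulfonamide anion breaks no bond at the stereocentre, so the S configuration of L-alaninol is retained.

Step 13
Reactants: 14 1-[3-iodo-2-methoxy-6-(methoxymethoxy)phenyl]-4-methoxy-5-(methoxymethoxy)-7-methylnaphthalene; 17 (S)-2-methyl-1-(2-nitrophenylsulfonyl)aziridine; 18 tert-butyl acrylate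
Product: 20 tert-butyl 2-[(1R,3S)-8-methoxy-7-[4-methoxy-5-(methoxymethoxy)-7-methylnaphthalen-1-yl]-6-(methoxymethoxy)-3-methyl-2-(2-nitrophenylsulfonyl)-1,2,3,4-tetrahydroisoquinolin-1-yl]acetate, via open-chain cinnamate sulfonamide 19 (not isolated)
Conditions: Pd(OAc)2 (10 mol %), P(2-furyl)3 (22 mol %), norbornene (2 equiv), Cs2CO3 (3 equiv), 17 (1.5 equiv), 18 (2 equiv), MeCN, 80 °C
Reagents that add atoms: none
Why: Zerovalent palladium inserts into C8a–I, norbornene carbopalladation brings the metal next to C4a–H, and the five-membered palladacycle formed by C–H metalation opens aziridine 17 at its unsubstituted carbon in an SN2-like oxidative addition to tetravalent palladium, after which reductive elimination forges C4–C4a. Now flanked by two ortho groups, the aryl–norbornyl palladium species expels norbornene by β-carbon elimination, the C8a–palladium bond adds to acrylate 18 in a Heck reaction (C8a–C1) to give 19, and the caesium sulfonamidate closes ring B by a 6-exo-trig aza-Michael addition (N2–C1). The closest known reaction type is this same three-component Catellani reaction of ortho-substituted aryl iodides with N-sulfonyl 2-alkylaziridines and acrylates, an established entry to 1,3-disubstituted tetrahydroisoquinolines, so only the biaryl substrate is new. C3 is no reaction site and passes its S configuration on from 17, while C1 is set under substrate control by C3 in a reversible addition that should settle on the 1,3-cis (1R) isomer, where both substituents stand pseudo-axial and escape allylic strain with the sulfonyl group; either epimer serves because C1 becomes trigonal in step 15. The step needs site selectivity (C4a–H is the only C–H ortho to C8a), relay before direct Heck coupling (the C8 methoxy group speeds norbornene insertion and later forces its extrusion, and norbornene is in excess) and Heck termination ahead of C–N reductive elimination to an indoline (excess acrylate and a weakly donating monophosphine).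

Step 14
Reactants: 20 tert-butyl 2-[(1R,3S)-8-methoxy-7-[4-methoxy-5-(methoxymethoxy)-7-methylnaphthalen-1-yl]-6-(methoxymethoxy)-3-methyl-2-(2-nitrophenylsulfonyl)-1,2,3,4-tetrahydroisoquinolin-1-yl]acetate
Product: 21 tert-butyl 2-[(1R,3S)-8-methoxy-7-[4-methoxy-5-(methoxymethoxy)-7-methylnaphthalen-1-yl]-6-(methoxymethoxy)-3-methyl-1,2,3,4-tetrahydroisoquinolin-1-yl]acetate
Conditions: PhSH, K2CO3, DMF, rt
Reagents that add atoms: none
Why: Fukuyama denosylation, in which the thiolate adds to the ipso carbon of the nitroarene (SNAr through a Meisenheimer adduct), SO2 is lost and the secondary amine is released without touching the ester, the acetals or C3.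

Step 15
Reactants: 21 tert-butyl 2-[(1R,3S)-8-methoxy-7-[4-methoxy-5-(methoxymethoxy)-7-methylnaphthalen-1-yl]-6-(methoxymethoxy)-3-methyl-1,2,3,4-tetrahydroisoquinolin-1-yl]acetate
Product: 23 tert-butyl (2Z)-2-[(3S)-8-methoxy-7-[4-methoxy-5-(methoxymethoxy)-7-methylnaphthalen-1-yl]-6-(methoxymethoxy)-3-methyl-3,4-dihydroisoquinolin-1(2H)-ylidene]acetate, via N-chloroamine 22 (not isolated)
Conditions: NCS (1.05 equiv), CH2Cl2, 0 °C; then DBU (2 equiv), 0 °C → rt
Reagents that add atoms: none
Why: N-chlorination and base-induced dehydrochlorination, the standard passage from tetrahydro- to 3,4-dihydroisoquinolines, should remove the more acidic benzylic C1–H rather than C3–H, and the imine tautomerises to the hydrogen-bonded (Z)-vinylogous carbamate, a sink that erases C1 and leaves C3 untouched.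

Step 16
Reactants: 23 tert-butyl (2Z)-2-[(3S)-8-methoxy-7-[4-methoxy-5-(methoxymethoxy)-7-methylnaphthalen-1-yl]-6-(methoxymethoxy)-3-methyl-3,4-dihydroisoquinolin-1(2H)-ylidene]acetate
Product: 25 (3S)-7-(5-hydroxy-4-methoxy-7-methylnaphthalen-1-yl)-8-methoxy-1,3-dimethyl-3,4-dihydroisoquinolin-6-ol, via imino acid 24 (not isolated)
Conditions: TFA/CH2Cl2 1:1, H2O (5 equiv), 0 °C → rt; evaporate; MeCN, 50 °C; aq. NaHCO3
Reagents that add atoms: none
Why: Acidolysis cleaves the tert-butyl ester and both phenolic MOM acetals, and the resulting β-imino acid decarboxylates like a β-keto acid so that the former acrylate α-carbon remains as the C1 methyl group, while the methyl ethers and the C3 centre are inert to these conditions.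

**Compound list**

1 | 2-bromo-5-methoxybenzaldehyde | COc1ccc(Br)c(C=O)c1 | starting material
2 | diethyl succinate | CCOC(=O)CCC(=O)OCC | starting material
3 | (E)-4-(2-bromo-5-methoxyphenyl)-3-(ethoxycarbonyl)but-3-enoic acid | CCOC(=O)/C(CC(=O)O)=C/c1cc(OC)ccc1Br | intermediate
4 | ethyl 4-acetoxy-8-bromo-5-methoxynaphthalene-2-carboxylate | CCOC(=O)c1cc(OC(C)=O)c2c(OC)ccc(Br)c2c1 | intermediate
5 | 5-bromo-3-(hydroxymethyl)-8-methoxynaphthalen-1-ol | COc1ccc(Br)c2cc(CO)cc(O)c12 | intermediate
6 | [8-bromo-5-methoxy-4-(methoxymethoxy)naphthalen-2-yl]methanol | COCOc1cc(CO)cc2c(Br)ccc(OC)c12 | intermediate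
7 | 1-bromo-7-(bromomethyl)-4-methoxy-5-(methoxymethoxy)naphthalene | COCOc1cc(CBr)cc2c(Br)ccc(OC)c12 | intermediate
8 | 1-bromo-4-methoxy-5-(methoxymethoxy)-7-methylnaphthalene | COCOc1cc(C)cc2c(Br)ccc(OC)c12 | intermediate
9 | 2-[4-methoxy-5-(methoxymethoxy)-7-methylnaphthalen-1-yl]-4,4,5,5-tetramethyl-1,3,2-dioxaborolane | COCOc1cc(C)cc2c(B3OC(C)(C)C(C)(C)O3)ccc(OC)c12 | intermediate
10 | 2-bromoresorcinol (2-bromobenzene-1,3-diol) | Oc1cccc(O)c1Br | starting material
11 | 2-bromo-3-(methoxymethoxy)phenol | COCOc1cccc(O)c1Br | intermediate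
12 | 2-[4-methoxy-5-(methoxymethoxy)-7-methylnaphthalen-1-yl]-3-(methoxymethoxy)phenol | COCOc1cccc(O)c1-c1ccc(OC)c2c(OCOC)cc(C)cc12 | intermediate
13 | 6-iodo-2-[4-methoxy-5-(methoxymethoxy)-7-methylnaphthalen-1-yl]-3-(methoxymethoxy)phenol | COCOc1ccc(I)c(O)c1-c1ccc(OC)c2c(OCOC)cc(C)cc12 | intermediate
14 | 1-[3-iodo-2-methoxy-6-(methoxymethoxy)phenyl]-4-methoxy-5-(methoxymethoxy)-7-methylnaphthalene | COCOc1ccc(I)c(OC)c1-c1ccc(OC)c2c(OCOC)cc(C)cc12 | intermediate
15 | L-alaninol, (S)-2-aminopropan-1-ol | C[C@H](N)CO | starting material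
16 | (S)-2-[(2-nitrophenyl)sulfonylamino]propyl 2-nitrobenzenesulfonate | C[C@H](NS(=O)(=O)c1ccccc1[N+](=O)[O-])COS(=O)(=O)c1ccccc1[N+](=O)[O-] | intermediate
17 | (S)-2-methyl-1-(2-nitrophenylsulfonyl)aziridine | C[C@H]1CN1S(=O)(=O)c1ccccc1[N+](=O)[O-] | intermediate
18 | tert-butyl acrylate | C=CC(=O)OC(C)(C)C | starting material
19 | tert-butyl (E)-3-{2-methoxy-3-[4-methoxy-5-(methoxymethoxy)-7-methylnaphthalen-1-yl]-4-(methoxymethoxy)-6-[(2S)-2-{[(2-nitrophenyl)sulfonyl]amino}propyl]phenyl}prop-2-enoate | CC(C)(C)OC(=O)/C=C/c1c(OC)c(-c2ccc(OC)c3c(OCOC)cc(C)cc23)c(OCOC)cc1C[C@H](C)NS(=O)(=O)c1ccccc1[N+](=O)[O-] | intermediate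
20 | tert-butyl 2-[(1R,3S)-8-methoxy-7-[4-methoxy-5-(methoxymethoxy)-7-methylnaphthalen-1-yl]-6-(methoxymethoxy)-3-methyl-2-(2-nitrophenylsulfonyl)-1,2,3,4-tetrahydroisoquinolin-1-yl]acetate (1,3-cis) | CC(C)(C)OC(=O)C[C@@H]1c2c(OC)c(-c3ccc(OC)c4c(OCOC)cc(C)cc34)c(OCOC)cc2C[C@H](C)N1S(=O)(=O)c1ccccc1[N+](=O)[O-] | intermediate
21 | tert-butyl 2-[(1R,3S)-8-methoxy-7-[4-methoxy-5-(methoxymethoxy)-7-methylnaphthalen-1-yl]-6-(methoxymethoxy)-3-methyl-1,2,3,4-tetrahydroisoquinolin-1-yl]acetate | CC(C)(C)OC(=O)C[C@@H]1c2c(OC)c(-c3ccc(OC)c4c(OCOC)cc(C)cc34)c(OCOC)cc2C[C@H](C)N1 | intermediate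
22 | N-chloro derivative of 21 (2-chloro-1,2,3,4-tetrahydroisoquinoline, 1R,3S) | CC(C)(C)OC(=O)C[C@@H]1c2c(OC)c(-c3ccc(OC)c4c(OCOC)cc(C)cc34)c(OCOC)cc2C[C@H](C)N1Cl | intermediate
23 | tert-butyl (2Z)-2-[(3S)-8-methoxy-7-[4-methoxy-5-(methoxymethoxy)-7-methylnaphthalen-1-yl]-6-(methoxymethoxy)-3-methyl-3,4-dihydroisoquinolin-1(2H)-ylidene]acetate | CC(C)(C)OC(=O)/C=C1\N[C@@H](C)Cc2cc(OCOC)c(-c3ccc(OC)c4c(OCOC)cc(C)cc34)c(OC)c21 | intermediate
24 | 2-[(3S)-6-hydroxy-7-(5-hydroxy-4-methoxy-7-methylnaphthalen-1-yl)-8-methoxy-3-methyl-3,4-dihydroisoquinolin-1-yl]acetic acid | OC(=O)CC1=N[C@@H](C)Cc2cc(O)c(-c3ccc(OC)c4c(O)cc(C)cc34)c(OC)c21 | intermediate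
25 | (3S)-7-(5-hydroxy-4-methoxy-7-methylnaphthalen-1-yl)-8-methoxy-1,3-dimethyl-3,4-dihydroisoquinolin-6-ol | COc1c2c(cc(O)c1-c1ccc(OC)c3c(O)cc(C)cc13)C[C@H](C)N=C2C | target

**Step count**

- Total step count: 16 steps.
- Longest linear sequence: 14 steps (steps 1–7, 9–11, 13–16).

**Steps most likely to fail**

**Step 13.**
- What may go wrong: Heck coupling of the aryl palladium species before the norbornene relay; carbon–nitrogen reductive elimination of the sulfonamidate onto C8a after the alkylation; consumption of the strained electrophile by iodide or carbonate; attack of the transient ester enolate on the nitroarene.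

**Step 10.**
- What may go wrong: iodination para instead of ortho to the hydroxyl, a second iodination of ring A, or competing attack on the electron-rich naphthalene.
- Fallback: it sets out from 12 and comes back at 13. It replaces electrophilic substitution by directed ortho-metalation.
- Phenol 12 is carbamoylated (NaH, ClCONEt2, THF) to the O-aryl diethylcarbamate F1.
- s-BuLi/TMEDA at −78 °C lithiates next to the carbamate, the strongest director in the molecule, whose only free ortho position is the required carbon.
- I2 then gives the iodo carbamate F2, and NaOH in refluxing ethanol removes the carbamoyl group to return 13.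

**Step 15.**
- What may go wrong: chlorine transfer to the naphthalene or ring A, elimination toward C3, or closure of the ester α-carbon onto nitrogen.

**Further compounds**

F1 | step 10 | 2-[4-methoxy-5-(methoxymethoxy)-7-methylnaphthalen-1-yl]-3-(methoxymethoxy)phenyl diethylcarbamate | CCN(CC)C(=O)Oc1cccc(OCOC)c1-c1ccc(OC)c2c(OCOC)cc(C)cc12
F2 | step 10 | 6-iodo-2-[4-methoxy-5-(methoxymethoxy)-7-methylnaphthalen-1-yl]-3-(methoxymethoxy)phenyl diethylcarbamate | CCN(CC)C(=O)Oc1c(I)ccc(OCOC)c1-c1ccc(OC)c2c(OCOC)cc(C)cc12
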